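Locants: unprimed locants and rings A, C, B belong to the upper (epigallocatechin) unit; primed locants and rings D, F, E belong to the lower (catechin) unit. Substituents on rings B and E are given by ring letter.

## Analysis of the target

- The target 20 is epigallocatechin 3-O-gallate-(4β→8)-catechin: two flavan units joined by one bond from C4 of the upper unit to C8′ of the lower unit.
- The upper unit has three contiguous stereocentres, C2 (R), C3 (R) and C4 (R). The ring B aryl group and O3 are cis, the C4–C8′ bond is trans to O3, and O3 carries the galloyl ester.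
- The lower unit is a catechin: C2′ (R) and C3′ (S) are trans and the 3′-hydroxyl is free.
- The two sets of stereocentres are separated by the flat ring D, so neither can be expected to control the other strongly.
- Sensitive features are twelve phenols (two pyrogallol rings that oxidise in air), an aryl ester, and the C4–C8′ bond, which is benzylic to two phloroglucinol rings and is cleaved by acid.
- The hard points are the 4→8 (not 4→6) connectivity, the configuration at C4, telling the two secondary hydroxyls apart (O3 acylated, O3′ free), and a neutral final deprotection.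
- The plan rests on ring D: the oxygen on C8a′, C4a′ and the chain C4′–C3′–C2′ ending in ring E are the atoms of a 2′-hydroxychalcone. Forming O1′–C2′ closes ring F, and C8′, ortho to that oxygen, can already carry the finished upper unit.

## Retrosynthetic reasoning

**20 from 19.** The last operation cuts only the twelve O–benzyl bonds of 19. All phenols stay masked through every basic, acidic and oxidative step, and the air-sensitive polyphenol appears once, under neutral reducing conditions that leave the ester and the C4–C8′ bond alone.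

**19 from 18 from 17.** The C4′ methylene is traced back to a carbonyl: 19 from diol 18 by exchanging C4′–O for C4′–H, and 18 from ketone 17. Keeping the carbonyl late is deliberate. While it is present, ring D is an acylated, electron-poor phloroglucinol and the C4–C8′ bond is shielded from acid. The forward steps must remove one benzylic oxygen without touching the 3′-hydroxyl or the ester.

**17 from 14.** The C3′–O bond is cut: α-oxygenation of flavanone 14 through its silyl enol ether 15 and the silyloxy ketone 16. The C2′ aryl group sends the oxygen to the opposite face, and the α-ketol can settle in the trans form anyway, so the 2′,3′-trans relation comes from C2′.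

**14 from 12 and 13.** The ester C–O bond at O3 is cut to alcohol 12 and acid 13. At this point the molecule has a single hydroxyl. Earlier, the ester would not survive the organomagnesium and hydroxide steps. Later, once the 3′-hydroxyl exists, two secondary alcohols would compete and the less hindered one is the wrong one. No protecting group is therefore needed on O3 or O3′.

**12 from 11.** The O1′–C2′ bond is cut, opening ring F to the 2′-hydroxychalcone 11. This reduces the whole lower unit to a ring D phenol plus simple carbon pieces. The forward reaction is a conjugate addition of the C8a′ phenol with control of the C2′ face.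

**11 from 9 and 10.** The C2′=C3′ bond is cut by a retro-aldol condensation to methyl ketone 9 and aldehyde 10. Ring E and C2′ come from 10.

**9 from 8 from 7 from 6.** The acetyl group leaves ring D in two cuts: C3′–C4′ (methyl addition to aldehyde 7, then oxidation of carbinol 8) and C4a′–C4′ (ortho-formylation of phenol 6). Direct acetylation was not chosen: a Lewis acid at temperature threatens the C4–C8′ bond and could acylate para to the hydroxyl, which would later give the 4→6 isomer. A phenoxide-directed formylation is basic and can only go ortho, and the one free ortho carbon is C4a′.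

**6 from 3 and 5.** The C4–C8′ bond is cut to a C4 electrophile (ether 3) and phenol 5, which reacts through a carbon ortho to its hydroxyl. Ring C with C2 and C3 stays intact from nature. The forward step has to deliver C4 anti to O3 and ortho regiochemistry.

**3 from 2 from 1; 5 from 4.** Ether 3 comes from 2 by oxidation of C4–H, and 2 from natural 1 by benzylation of the phenols. Phenol 5 comes from 4 by partial benzylation.

## Alternatives that were turned down

**Alternative 1:** ring A is disconnected at C5–C6 and C8–C8a.
- Disconnection: C4 carries a malonate, A1, whose central carbon becomes C4a; the other three ring carbons come from dimethyl 3-oxopentanedioate, A2.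
- Forward key step: a double Claisen condensation under sodium and magnesium alkoxide conditions gives a cyclohexanetrione that aromatises to the phloroglucinol diester A3.
- For it: the C4–C8′ bond exists before ring A, so there is no Friedel–Crafts regiochemistry and no C4 cation. On connectivity it is stronger than the chosen route.
- Against it: the three stereocentres of ring C are not taken from nature; C2, C3 and C4 must be built in an open chain in A1. In A3 the C2 oxygen has the opposite configuration to O1–C2 of 20, so ring C must close by invertive substitution at an electron-rich benzylic carbon, where ionisation leaks towards the 2,3-trans series. The double condensation on a malonate with a bulky secondary substituent is hindered, and two ester groups must be removed afterwards.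
- Comparison: the chosen route offers ring C ready-made from 1 with two centres fixed and the third set by a reliable anti attack, in far fewer steps.

**Alternative 2:** ring C is disconnected at four bonds (C8a–O1, C4a–C4, C3–C4, O1–C2).
- Disconnection: ring A comes from an aryne released from silyl triflate A4, C4 from the formyl carbon of the lower unit's C8-carbaldehyde A5, and C2–C3 with the ester from the (Z)-enol gallate A6.
- Forward key step: fluoride releases the aryne, its [2+2] addition to the formyl group and ring-opening give an ortho-quinone methide, and a hetero-Diels–Alder reaction with A6 gives the fully benzylated target A7.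
- For it: it is by far the shortest plan and clearly stronger on step economy. The aryne polarity is matched (the carbonyl oxygen adds to the aryne carbon remote from the C5 benzyloxy group), the Z-alkene maps onto the 2,3-cis relation, and the gallate is already in place.
- Against it: C2, C3 and C4 are all created in one cycloaddition, and the only chirality present lies in ring F beyond the flat ring D. Little facial bias is to be expected, and the endo/exo ratio decides the 3,4 relation. An enol ester is a weak partner for an electron-rich quinone methide, and the aldehyde is flanked by two ortho oxygens.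
- Comparison: the chosen route gives certainty for C2 and C3 (from 1) and for C4 (substrate control), and leaves one centre to a catalyst with separable diastereomers.

**Alternative 3:** ring D is disconnected at C8′–C8a′ and C6′–C7′.
- Disconnection: ring D is assembled from the ynol silyl ether A8 on C4 and the cyclobutenone A9.
- Forward key step: a thermal cascade (ring-opening to a vinylketene, [2+2] addition to the alkyne, second ring-opening, 6π closure, tautomerisation) gives the phenol A10.
- For it: the mechanism fixes the substitution of ring D, with the upper unit on C8′ and the free hydroxyl on C8a′. On regiochemistry it is stronger than the arylation of step 4, and the conditions are neutral.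
- Against it: A8 needs an alkynylation at C4 and an ynol ether synthesis on a hindered secondary carbon. A9 is a chiral, multiply substituted cyclobutenone with its own multistep synthesis. In A10 ring F is still open, and its C2′ oxygen has the opposite configuration to O1′–C2′ of 20, so closure again needs inversion at an electron-rich benzylic carbon.
- Comparison: the chosen route buys ring D as 4, answers the regiochemical doubt with a directed formylation (and a blocked nucleophile in reserve), and needs many fewer steps.

Key step: step 9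

Remark on the chemistry: aldehyde 10 and acid 13 are catalogue compounds. Which member of the pseudoenantiomeric catalyst pair is matched to the upper unit in step 9 cannot be derived beforehand; the route is written for the one that gives the (2′S)-flavanone.

## Route

Step 1
Reactants: 1 (−)-epigallocatechin
Product: 2 (2R,3R)-5,7-bis(benzyloxy)-2-[3,4,5-tris(benzyloxy)phenyl]chroman-3-ol (pentabenzyl epigallocatechin)
Conditions: BnBr (5.5 equiv), K2CO3, DMF, −20 °C → rt, argon
Reagents that add atoms: benzyl bromide, BrCc1ccccc1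
Why: Williamson ether synthesis on the five phenols only, since the carbonate does not deprotonate the C3 alcohol; low temperature and exclusion of air limit C-benzylation of ring A and base-induced opening at C2, so the (2R,3R) configuration of 1 is kept.

Step 2
Reactants: 2 pentabenzyl epigallocatechin
Product: 3 4β-(2-ethoxyethoxy) derivative of 2 (2,3-cis, 3,4-trans, 3-OH free)
Conditions: DDQ (2 equiv), 2-ethoxyethanol (5 equiv), CH2Cl2, rt
Reagents that add atoms: 2-ethoxyethanol, CCOCCO
Why: Benzylic oxidation by hydride abstraction with DDQ at C4, the position activated by the ring A oxygens; the cation is trapped by the alcohol on the face opposite the axial C3 hydroxyl, and this C4 configuration is lost again in step 4.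

Step 3
Reactants: 4 phloroglucinol
Product: 5 3,5-bis(benzyloxy)phenol
Conditions: BnBr (2 equiv), K2CO3, DMF, 0 °C → rt
Reagents that add atoms: benzyl bromide, BrCc1ccccc1
Why: Statistical Williamson etherification of a cheap symmetrical triol; the dibenzyl ether is separated by chromatography from mono- and tribenzyl ethers and C-benzylated material, which is acceptable on a one-step side branch.

Step 4
Reactants: 3 4β-(2-ethoxyethoxy) pentabenzyl epigallocatechin; 5 3,5-bis(benzyloxy)phenol (4 equiv)
Product: 6 pentabenzyl epigallocatechin carrying at C4 (β, trans to O3) a 4,6-bis(benzyloxy)-2-hydroxyphenyl group (ring D: OH on C8a′, benzyloxy on C5′ and C7′)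
Conditions: TMSOTf (0.2 equiv), CH2Cl2, −78 → −40 °C; NaHCO3 aq
Reagents that add atoms: none
Why: Friedel–Crafts-type arylation: the Lewis acid ionises the chelating C4 ether to the ring A stabilised cation, which the excess phenol traps through the carbon between its hydroxyl and one benzyloxy group (less hindered than the carbon between two benzyloxy groups, two such sites, and the site at which this phenol is alkylated by allylic and benzylic cations). Attack anti to the axial C3 oxygen of the 2,3-cis half-chair sets C4 as 3,4-trans (4β), the normal outcome for epicatechin-type C4 cations; the excess of 5 suppresses self-arylation of 3 and a second arylation of 6.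

Step 5
Reactants: 6 C4-aryl phenol
Product: 7 aldehyde, ring D now 4,6-bis(benzyloxy)-3-formyl-2-hydroxyphenyl (formyl on C4a′)
Conditions: MgCl2 (3 equiv), Et3N (6 equiv), paraformaldehyde (10 equiv), THF, reflux
Reagents that add atoms: paraformaldehyde (as formaldehyde), C=O
Why: Magnesium-mediated ortho-formylation (Casnati–Skattebøl): the magnesium phenoxide delivers formaldehyde only to a carbon ortho to the phenol oxygen, and the single free ortho carbon is C4a′, so the acyl carbon cannot end up para to the hydroxyl; a second formaldehyde accepts the hydride. The medium is basic, so the acid-labile C4–C8′ bond is not at risk.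

Step 6
Reactants: 7 aldehyde
Product: 8 carbinol, ring D now 4,6-bis(benzyloxy)-2-hydroxy-3-(1-hydroxyethyl)phenyl (both carbinol epimers)
Conditions: MeMgBr (5 equiv), THF, 0 °C → rt; NH4Cl aq
Reagents that add atoms: methylmagnesium bromide, C[Mg]Br
Why: Grignard addition to the aldehyde after deprotonation of the phenol and the C3 alcohol (hence the excess); the new carbinol centre is formed without control and is removed in step 7.

Step 7
Reactants: 8 carbinol
Product: 9 methyl ketone, ring D now 3-acetyl-4,6-bis(benzyloxy)-2-hydroxyphenyl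
Conditions: MnO2 (activated, excess), CH2Cl2, rt
Reagents that add atoms: none
Why: Selective MnO2 oxidation of the activated benzylic alcohol to the aryl ketone; the non-benzylic C3 alcohol and the benzyl ethers are not touched.

Step 8
Reactants: 9 methyl ketone; 10 3,4-bis(benzyloxy)benzaldehyde (1.5 equiv)
Product: 11 2′-hydroxychalcone, ring D now 4,6-bis(benzyloxy)-2-hydroxy-3-[(E)-3-(3,4-bis(benzyloxy)phenyl)prop-2-enoyl]phenyl
Conditions: KOH (50% aq), EtOH–THF, rt; cold dilute HCl
Reagents that add atoms: none
Why: Claisen–Schmidt (crossed aldol) condensation of the methyl ketone enolate with the non-enolisable aldehyde; E1cB dehydration gives the (E)-enone, and in strong base the product rests as the chalcone phenoxide, not as the flavanone.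

Step 9
Reactants: 11 2′-hydroxychalcone
Product: 12 flavanone: (2′S)-5′,7′-bis(benzyloxy)-2′-[3,4-bis(benzyloxy)phenyl]chroman-4′-one joined through C8′ to C4 (β) of pentabenzyl epigallocatechin, 3-OH free
Conditions: N-[3,5-bis(trifluoromethyl)phenyl]thiourea of 9-amino-9-deoxy-epi-quinine or -epi-quinidine (20 mol %, pseudoenantiomer chosen for the 2′S configuration), toluene, 0 °C → rt
Reagents that add atoms: none
Why: Intramolecular oxa-Michael addition under bifunctional catalysis: the quinuclidine nitrogen takes the proton of the C8a′ hydroxyl while the thiourea N–H bonds hold the enone carbonyl, the phenoxide oxygen adds to the β-carbon to form O1′–C2′, and protonation of the enolate at C3′ releases the catalyst. The closest known reaction is the amine–thiourea and cinchona-base catalysed cyclisation of 2′-hydroxychalcones to flavanones, the non-enzymatic counterpart of chalcone isomerase. Ring F closes in a 6-endo-trig mode (the C2′=C3′ bond lies inside the new ring), which is allowed. The new stereocentre C2′ is set by the catalyst, which shields one face of the bound enone; the chiral upper unit on the neighbouring C8′ makes the two outcomes diastereomeric, so the catalyst is either matched or mismatched with it. Site selectivity is secured by the substrate: the only phenol is on C8a′, so the pyranone can fuse only next to C8′ (4→8 connectivity), and the aliphatic C3 hydroxyl would have to form a nine-membered ring. The C5′ benzyloxy group keeps the aroyl group out of the ring D plane, which weakens the O–H···O=C bond that stabilises the open form and should place the equilibrium on the flavanone side. The selectivity needed is kinetic facial selectivity: because the addition is reversible the reaction is stopped at conversion and not left to equilibrate, and the C2′ epimers, being diastereomers, can be separated and the minor one reopened with base to 11.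

Step 10
Reactants: 12 flavanone; 13 3,4,5-tris(benzyloxy)benzoic acid (2 equiv)
Product: 14 3-O-[3,4,5-tris(benzyloxy)benzoyl] ester of 12
Conditions: DCC (2.2 equiv), DMAP (1 equiv), CH2Cl2, rt
Reagents that add atoms: none
Why: Steglich esterification (carbodiimide activation, DMAP acyl transfer) of the only hydroxyl in 12; placing the gallate here avoids the strongly basic steps 6 and 8 and removes any need to distinguish O3 from the C3′ hydroxyl that appears in step 11.

Step 11
Reactants: 14 flavanone gallate
Product: 17 gallate of the (2′R,3′R)-3′-hydroxyflavanone (2′,3′-trans dihydroflavonol; 14 with OH on C3′), via trimethylsilyl enol ether 15 (not isolated), via 3′-O-trimethylsilyl ketone 16 (not isolated)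
Conditions: (a) TMSOTf, Et3N, CH2Cl2, 0 °C, crude; (b) mCPBA, NaHCO3, CH2Cl2, −20 °C; (c) citric acid, MeOH–THF, 0 °C
Reagents that add atoms: 3-chloroperoxybenzoic acid (mCPBA), O=C(OO)c1cccc(Cl)c1; trimethylsilyl trifluoromethanesulfonate, C[Si](C)(C)OS(=O)(=O)C(F)(F)F (its silyl group is carried by 15 and 16 only)
Why: Rubottom oxidation: soft enolisation (silyl triflate and amine, no free enolate, hence no β-elimination of the C8a′ phenoxide) gives the silyl enol ether, the peracid epoxidises it on the face opposite the C2′ aryl group, and epoxide opening with 1,4-silyl shift gives the α-silyloxy ketone, which mild acid desilylates. The 3′-oxygen therefore ends trans to the C2′ aryl group (2′R,3′R), which is also the more stable arrangement of a dihydroflavonol.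

Step 12
Reactants: 17 dihydroflavonol gallate
Product: 18 3′,4′-diol (17 with C4′ carbonyl reduced to CH–OH, both C4′ epimers)
Conditions: NaBH4, THF–MeOH, −20 → 0 °C
Reagents that add atoms: none
Why: Hydride reduction of the aryl ketone to the benzylic alcohol; the aryl ester is not reduced by NaBH4 at low temperature, and the configuration at C4′ is irrelevant because C4′ becomes a methylene group in step 13.

Step 13
Reactants: 18 3′,4′-diol
Product: 19 dodeca-O-benzyl target: benzyl-protected epigallocatechin gallate-(4β→8)-catechin with free 3′-hydroxyl (2′R,3′S)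
Conditions: Et3SiH (5 equiv), CF3CO2H (3 equiv), CH2Cl2, −40 → 0 °C
Reagents that add atoms: none
Why: Ionic hydrogenation: acid ionises only the C4′ hydroxyl, whose cation is stabilised by the three oxygens of ring D, and the silane delivers hydride; the non-benzylic C3′ hydroxyl and the ester stay, and C2′ and C3′ are not involved.

Step 14
Reactants: 19 dodeca-O-benzyl target
Product: 20 epigallocatechin 3-O-gallate-(4β→8)-catechin (target)
Conditions: H2 (1 atm), Pd(OH)2 on carbon, THF–MeOH–H2O, rt; filtration under argon, lyophilisation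
Reagents that add atoms: none
Why: Global hydrogenolysis of the twelve O-benzyl groups under neutral conditions; the aryl ester, the ring C–O bonds and the C4–C8′ bond are stable to hydrogen over palladium, and inert work-up protects the pyrogallol rings from air.

## Compound list

1 | (−)-epigallocatechin | O[C@@H]1Cc2c(O)cc(O)cc2O[C@@H]1c1cc(O)c(O)c(O)c1 | starting material
2 | (2R,3R)-5,7-bis(benzyloxy)-2-[3,4,5-tris(benzyloxy)phenyl]chroman-3-ol | O[C@@H]1Cc2c(OCc3ccccc3)cc(OCc3ccccc3)cc2O[C@@H]1c1cc(OCc2ccccc2)c(OCc2ccccc2)c(OCc2ccccc2)c1 | intermediate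
3 | 4β-(2-ethoxyethoxy) derivative of 2 (3,4-trans) | O[C@@H]1[C@@H](OCCOCC)c2c(OCc3ccccc3)cc(OCc3ccccc3)cc2O[C@@H]1c1cc(OCc2ccccc2)c(OCc2ccccc2)c(OCc2ccccc2)c1 | intermediate
4 | phloroglucinol | Oc1cc(O)cc(O)c1 | starting material
5 | 3,5-bis(benzyloxy)phenol | Oc1cc(OCc2ccccc2)cc(OCc2ccccc2)c1 | intermediate
6 | 4β-[4,6-bis(benzyloxy)-2-hydroxyphenyl] pentabenzyl epigallocatechin | O[C@@H]1[C@@H](c2c(OCc3ccccc3)cc(OCc3ccccc3)cc2O)c2c(OCc3ccccc3)cc(OCc3ccccc3)cc2O[C@@H]1c1cc(OCc2ccccc2)c(OCc2ccccc2)c(OCc2ccccc2)c1 | intermediate
7 | 6 with formyl on C4a′ | O[C@@H]1[C@@H](c2c(OCc3ccccc3)cc(OCc3ccccc3)c(C=O)c2O)c2c(OCc3ccccc3)cc(OCc3ccccc3)cc2O[C@@H]1c1cc(OCc2ccccc2)c(OCc2ccccc2)c(OCc2ccccc2)c1 | intermediate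
8 | 6 with 1-hydroxyethyl on C4a′ (carbinol epimers) | O[C@@H]1[C@@H](c2c(OCc3ccccc3)cc(OCc3ccccc3)c(C(C)O)c2O)c2c(OCc3ccccc3)cc(OCc3ccccc3)cc2O[C@@H]1c1cc(OCc2ccccc2)c(OCc2ccccc2)c(OCc2ccccc2)c1 | intermediate
9 | 6 with acetyl on C4a′ | O[C@@H]1[C@@H](c2c(OCc3ccccc3)cc(OCc3ccccc3)c(C(C)=O)c2O)c2c(OCc3ccccc3)cc(OCc3ccccc3)cc2O[C@@H]1c1cc(OCc2ccccc2)c(OCc2ccccc2)c(OCc2ccccc2)c1 | intermediate
10 | 3,4-bis(benzyloxy)benzaldehyde | O=Cc1ccc(OCc2ccccc2)c(OCc2ccccc2)c1 | starting material
11 | 2′-hydroxychalcone (precursor of the key step, free 3-OH) | O[C@@H]1[C@@H](c2c(OCc3ccccc3)cc(OCc3ccccc3)c(C(=O)/C=C/c3ccc(OCc4ccccc4)c(OCc4ccccc4)c3)c2O)c2c(OCc3ccccc3)cc(OCc3ccccc3)cc2O[C@@H]1c1cc(OCc2ccccc2)c(OCc2ccccc2)c(OCc2ccccc2)c1 | intermediate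
12 | (2′S)-flavanone, 4→8 linked (product of the key step, free 3-OH) | O[C@@H]1[C@@H](c2c(OCc3ccccc3)cc(OCc3ccccc3)c3c2O[C@H](c2ccc(OCc4ccccc4)c(OCc4ccccc4)c2)CC3=O)c2c(OCc3ccccc3)cc(OCc3ccccc3)cc2O[C@@H]1c1cc(OCc2ccccc2)c(OCc2ccccc2)c(OCc2ccccc2)c1 | intermediate
13 | 3,4,5-tris(benzyloxy)benzoic acid | O=C(O)c1cc(OCc2ccccc2)c(OCc2ccccc2)c(OCc2ccccc2)c1 | starting material
14 | 3-O-[3,4,5-tris(benzyloxy)benzoyl] ester of 12 | O=C(O[C@@H]1[C@@H](c2c(OCc3ccccc3)cc(OCc3ccccc3)c3c2O[C@H](c2ccc(OCc4ccccc4)c(OCc4ccccc4)c2)CC3=O)c2c(OCc3ccccc3)cc(OCc3ccccc3)cc2O[C@@H]1c1cc(OCc2ccccc2)c(OCc2ccccc2)c(OCc2ccccc2)c1)c1cc(OCc2ccccc2)c(OCc2ccccc2)c(OCc2ccccc2)c1 | intermediate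
15 | 4′-trimethylsilyloxy flav-3′-ene (silyl enol ether of 14) | O=C(O[C@@H]1[C@@H](c2c(OCc3ccccc3)cc(OCc3ccccc3)c3c2O[C@H](c2ccc(OCc4ccccc4)c(OCc4ccccc4)c2)C=C3O[Si](C)(C)C)c2c(OCc3ccccc3)cc(OCc3ccccc3)cc2O[C@@H]1c1cc(OCc2ccccc2)c(OCc2ccccc2)c(OCc2ccccc2)c1)c1cc(OCc2ccccc2)c(OCc2ccccc2)c(OCc2ccccc2)c1 | intermediate (not isolated)
16 | 3′-O-trimethylsilyl ether of 17 | O=C(O[C@@H]1[C@@H](c2c(OCc3ccccc3)cc(OCc3ccccc3)c3c2O[C@H](c2ccc(OCc4ccccc4)c(OCc4ccccc4)c2)[C@@H](O[Si](C)(C)C)C3=O)c2c(OCc3ccccc3)cc(OCc3ccccc3)cc2O[C@@H]1c1cc(OCc2ccccc2)c(OCc2ccccc2)c(OCc2ccccc2)c1)c1cc(OCc2ccccc2)c(OCc2ccccc2)c(OCc2ccccc2)c1 | intermediate (not isolated)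
17 | (2′R,3′R)-3′-hydroxyflavanone gallate (2′,3′-trans) | O=C(O[C@@H]1[C@@H](c2c(OCc3ccccc3)cc(OCc3ccccc3)c3c2O[C@H](c2ccc(OCc4ccccc4)c(OCc4ccccc4)c2)[C@@H](O)C3=O)c2c(OCc3ccccc3)cc(OCc3ccccc3)cc2O[C@@H]1c1cc(OCc2ccccc2)c(OCc2ccccc2)c(OCc2ccccc2)c1)c1cc(OCc2ccccc2)c(OCc2ccccc2)c(OCc2ccccc2)c1 | intermediate
18 | 3′,4′-diol gallate (C4′ epimers) | O=C(O[C@@H]1[C@@H](c2c(OCc3ccccc3)cc(OCc3ccccc3)c3c2O[C@H](c2ccc(OCc4ccccc4)c(OCc4ccccc4)c2)[C@@H](O)C3O)c2c(OCc3ccccc3)cc(OCc3ccccc3)cc2O[C@@H]1c1cc(OCc2ccccc2)c(OCc2ccccc2)c(OCc2ccccc2)c1)c1cc(OCc2ccccc2)c(OCc2ccccc2)c(OCc2ccccc2)c1 | intermediate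
19 | dodeca-O-benzyl target with free 3′-hydroxyl | O=C(O[C@@H]1[C@@H](c2c(OCc3ccccc3)cc(OCc3ccccc3)c3c2O[C@H](c2ccc(OCc4ccccc4)c(OCc4ccccc4)c2)[C@@H](O)C3)c2c(OCc3ccccc3)cc(OCc3ccccc3)cc2O[C@@H]1c1cc(OCc2ccccc2)c(OCc2ccccc2)c(OCc2ccccc2)c1)c1cc(OCc2ccccc2)c(OCc2ccccc2)c(OCc2ccccc2)c1 | intermediate
20 | epigallocatechin 3-O-gallate-(4β→8)-catechin | O=C(O[C@@H]1[C@@H](c2c(O)cc(O)c3c2O[C@H](c2ccc(O)c(O)c2)[C@@H](O)C3)c2c(O)cc(O)cc2O[C@@H]1c1cc(O)c(O)c(O)c1)c1cc(O)c(O)c(O)c1 | target

## Step count and least certain steps

Total: 14 steps. Longest linear sequence: 13 steps (from 1 through steps 1, 2 and 4 to 14); step 3 is a one-step side branch.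

**Step 9 (key step).**
- Risk: low facial selectivity at C2′, either because the catalyst's preference is opposed by the upper unit or because reversible ring-opening under the basic catalyst lets the epimers equilibrate. Turnover may also be slow, since the reacting phenol is hydrogen-bonded to the carbonyl and flanked by the upper unit.
- Fallback (activated acceptor, the variant of this cyclisation with the strongest catalyst control): it sets out from 7. Aldol addition of the lithium enolate of tert-butyl acetate (LiN(iPr)2, THF, −78 °C, excess) gives the tert-butyl β-hydroxy ester F1. MnO2 oxidises it to the β-keto ester F2. Knoevenagel condensation with 10 (piperidine, acetic acid) gives the alkylidene β-keto ester F3. The amine–thiourea of step 9, as the pseudoenantiomer that leads here to the 2′S series, then closes ring F at low temperature to the tert-butyl flavanone-3′-carboxylate F4, in which both carbonyl groups bind the thiourea. Warming with TsOH removes the tert-butyl group and decarboxylates, which brings the sequence back to 12.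

**Step 4.**
- Risk: arylation through the carbon para to the hydroxyl of 5 (between the two benzyloxy groups), giving a constitutional isomer; oligomerisation by attack of ring A of a second molecule of 3, or a second arylation of 6.
- Fallback (blocked nucleophile): it sets out from 3 and 5. Bromination of 5 (NBS) and separation gives 4-bromo-3,5-bis(benzyloxy)phenol F5, in which the para carbon is occupied. Under the conditions of step 4, 3 and F5 can only give the C6′-bromo analogue of 6, bromide F6. Bromine–lithium exchange (n-BuLi in excess, THF, −78 °C, then methanol) replaces bromine by hydrogen and returns to 6. The regiochemical question is thereby moved to a small phenol whose isomers are separable.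

**Step 11.**
- Risk: opening of ring F by β-elimination of the C8a′ phenoxide during enolisation, with loss of the C2′ configuration; oxidation of the electron-rich benzyloxy arenes by the peracid.
- Fallback (hydroboration instead of enol oxidation, which also bypasses steps 12 and 13): it sets out from 14. NaBH4 gives the flavan-4′-ol F7. Dehydration (pyridinium p-toluenesulfonate, warm toluene) gives the flav-3′-ene F8. Hydroboration (BH3·THF) places boron on C3′, away from the aryl-stabilised C4′ and anti to the C2′ aryl group, and oxidation with NaBO3 (mild enough for the ester) gives the 2′,3′-trans alcohol 19 directly.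

**Step 13.**
- Risk: acid-induced heterolysis of the C4–C8′ bond once ring D is electron-rich again; loss of H3′ from the C4′ cation (to the enol and then the flavan-3′-one) in competition with hydride transfer.
- Fallback (hydrogenolysis instead of ionic reduction): the C4′ hydroxyl is left in 18 and removed in the last step together with the benzyl groups. Hydrogen over Pd(OH)2 on carbon with a little acetic acid cleaves the activated benzylic C4′–O bond, as in the classical reduction of flavan-3,4-diols to flavan-3-ols. The fallback sets out from 18 and arrives at 20 without any new compound (entry F0).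

## Further compounds

F1 | step 9 | 6 with 3-tert-butoxy-1-hydroxy-3-oxopropyl on C4a′ (tert-butyl β-hydroxy ester) | O[C@@H]1[C@@H](c2c(OCc3ccccc3)cc(OCc3ccccc3)c(C(O)CC(=O)OC(C)(C)C)c2O)c2c(OCc3ccccc3)cc(OCc3ccccc3)cc2O[C@@H]1c1cc(OCc2ccccc2)c(OCc2ccccc2)c(OCc2ccccc2)c1
F2 | step 9 | tert-butyl β-keto ester on C4a′ | O[C@@H]1[C@@H](c2c(OCc3ccccc3)cc(OCc3ccccc3)c(C(=O)CC(=O)OC(C)(C)C)c2O)c2c(OCc3ccccc3)cc(OCc3ccccc3)cc2O[C@@H]1c1cc(OCc2ccccc2)c(OCc2ccccc2)c(OCc2ccccc2)c1
F3 | step 9 | alkylidene β-keto ester (tert-butyl 2-aroyl-3-[3,4-bis(benzyloxy)phenyl]acrylate, E/Z mixture) | O[C@@H]1[C@@H](c2c(OCc3ccccc3)cc(OCc3ccccc3)c(C(=O)C(=Cc3ccc(OCc4ccccc4)c(OCc4ccccc4)c3)C(=O)OC(C)(C)C)c2O)c2c(OCc3ccccc3)cc(OCc3ccccc3)cc2O[C@@H]1c1cc(OCc2ccccc2)c(OCc2ccccc2)c(OCc2ccccc2)c1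
F4 | step 9 | tert-butyl (2′S)-flavanone-3′-carboxylate (12 with CO2tBu on C3′) | O[C@@H]1[C@@H](c2c(OCc3ccccc3)cc(OCc3ccccc3)c3c2O[C@H](c2ccc(OCc4ccccc4)c(OCc4ccccc4)c2)C(C(=O)OC(C)(C)C)C3=O)c2c(OCc3ccccc3)cc(OCc3ccccc3)cc2O[C@@H]1c1cc(OCc2ccccc2)c(OCc2ccccc2)c(OCc2ccccc2)c1
F5 | step 4 | 4-bromo-3,5-bis(benzyloxy)phenol | Oc1cc(OCc2ccccc2)c(Br)c(OCc2ccccc2)c1
F6 | step 4 | C6′-bromo analogue of 6 | O[C@@H]1[C@@H](c2c(OCc3ccccc3)c(Br)c(OCc3ccccc3)cc2O)c2c(OCc3ccccc3)cc(OCc3ccccc3)cc2O[C@@H]1c1cc(OCc2ccccc2)c(OCc2ccccc2)c(OCc2ccccc2)c1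
F7 | step 11 | flavan-4′-ol gallate (14 with C4′ carbonyl reduced, C4′ epimers) | O=C(O[C@@H]1[C@@H](c2c(OCc3ccccc3)cc(OCc3ccccc3)c3c2O[C@H](c2ccc(OCc4ccccc4)c(OCc4ccccc4)c2)CC3O)c2c(OCc3ccccc3)cc(OCc3ccccc3)cc2O[C@@H]1c1cc(OCc2ccccc2)c(OCc2ccccc2)c(OCc2ccccc2)c1)c1cc(OCc2ccccc2)c(OCc2ccccc2)c(OCc2ccccc2)c1
F8 | step 11 | flav-3′-ene gallate | O=C(O[C@@H]1[C@@H](c2c(OCc3ccccc3)cc(OCc3ccccc3)c3c2O[C@H](c2ccc(OCc4ccccc4)c(OCc4ccccc4)c2)C=C3)c2c(OCc3ccccc3)cc(OCc3ccccc3)cc2O[C@@H]1c1cc(OCc2ccccc2)c(OCc2ccccc2)c(OCc2ccccc2)c1)c1cc(OCc2ccccc2)c(OCc2ccccc2)c(OCc2ccccc2)c1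
F0 | step 13 | none | none
A1 | alternative 1 | dimethyl malonate carrying C4 (lower unit on C4, acetonide over O2 and O3) | COC(=O)C(C(=O)OC)[C@H](c1c(OCc2ccccc2)cc(OCc2ccccc2)c2c1O[C@H](c1ccc(OCc3ccccc3)c(OCc3ccccc3)c1)[C@@H](OCc1ccccc1)C2)[C@H]1OC(C)(C)O[C@H]1c1cc(OCc2ccccc2)c(OCc2ccccc2)c(OCc2ccccc2)c1
A2 | alternative 1 | dimethyl 3-oxopentanedioate | COC(=O)CC(=O)CC(=O)OC
A3 | alternative 1 | dimethyl 2,4,6-trihydroxyisophthalate ring A attached to C4 | COC(=O)c1c(O)c(C(=O)OC)c(O)c([C@H](c2c(OCc3ccccc3)cc(OCc3ccccc3)c3c2O[C@H](c2ccc(OCc4ccccc4)c(OCc4ccccc4)c2)[C@@H](OCc2ccccc2)C3)[C@H]2OC(C)(C)O[C@H]2c2cc(OCc3ccccc3)c(OCc3ccccc3)c(OCc3ccccc3)c2)c1O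
A4 | alternative 2 | 3,5-bis(benzyloxy)-2-(trimethylsilyl)phenyl trifluoromethanesulfonate | C[Si](C)(C)c1c(OCc2ccccc2)cc(OCc2ccccc2)cc1OS(=O)(=O)C(F)(F)F
A5 | alternative 2 | pentabenzyl catechin-8-carbaldehyde | O=Cc1c(OCc2ccccc2)cc(OCc2ccccc2)c2c1O[C@H](c1ccc(OCc3ccccc3)c(OCc3ccccc3)c1)[C@@H](OCc1ccccc1)C2
A6 | alternative 2 | (Z)-2-[3,4,5-tris(benzyloxy)phenyl]ethenyl 3,4,5-tris(benzyloxy)benzoate | O=C(O/C=C\c1cc(OCc2ccccc2)c(OCc2ccccc2)c(OCc2ccccc2)c1)c1cc(OCc2ccccc2)c(OCc2ccccc2)c(OCc2ccccc2)c1
A7 | alternative 2 | per-O-benzyl target | O=C(O[C@@H]1[C@@H](c2c(OCc3ccccc3)cc(OCc3ccccc3)c3c2O[C@H](c2ccc(OCc4ccccc4)c(OCc4ccccc4)c2)[C@@H](OCc2ccccc2)C3)c2c(OCc3ccccc3)cc(OCc3ccccc3)cc2O[C@@H]1c1cc(OCc2ccccc2)c(OCc2ccccc2)c(OCc2ccccc2)c1)c1cc(OCc2ccccc2)c(OCc2ccccc2)c(OCc2ccccc2)c1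
A8 | alternative 3 | C4-[(triisopropylsilyloxy)ethynyl] flavan (O3 tert-butyldimethylsilyl, benzyl protected) | CC(C)(C)[Si](C)(C)O[C@@H]1[C@@H](C#CO[Si](C(C)C)(C(C)C)C(C)C)c2c(OCc3ccccc3)cc(OCc3ccccc3)cc2O[C@@H]1c1cc(OCc2ccccc2)c(OCc2ccccc2)c(OCc2ccccc2)c1
A9 | alternative 3 | 3-benzyloxy-4-(acetonide side chain)cyclobut-2-en-1-one | O=C1C=C(OCc2ccccc2)C1C[C@@H]1OC(C)(C)O[C@H]1c1ccc(OCc2ccccc2)c(OCc2ccccc2)c1
A10 | alternative 3 | ring D phenol with free C8a′ hydroxyl, upper unit on C8′, acetonide chain on C4a′ | CC(C)(C)[Si](C)(C)O[C@@H]1[C@@H](c2c(O[Si](C(C)C)(C(C)C)C(C)C)cc(OCc3ccccc3)c(C[C@@H]3OC(C)(C)O[C@H]3c3ccc(OCc4ccccc4)c(OCc4ccccc4)c3)c2O)c2c(OCc3ccccc3)cc(OCc3ccccc3)cc2O[C@@H]1c1cc(OCc2ccccc2)c(OCc2ccccc2)c(OCc2ccccc2)c1
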